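**Remarks**
- Stereochemistry: the target has no stereocentre and no stereogenic axis, so its SMILES already defines the single compound to be made. The two stereocentres that arise on the way (the α‑methyl carbon in 6–15 and the carbinol carbon of 10) are carried as racemates or diastereomer mixtures and are erased before the key step.
- Nomenclature: the silyl enol ether 16 is numbered as a 1H‑indene (C1 = CH2, C3 = C–OSi). This puts the methoxy group on C4, the acetoxy group on C6 and the benzylic substituent on C7. The locants 4‑benzyl/5‑acetoxy/7‑methoxy belong to the indan‑1‑one 15 only; a "4‑benzyl‑5‑acetoxy‑7‑methoxy‑3‑silyloxy‑1H‑indene" would be the wrong regioisomer.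
- Labels and assumption: isocoumarin atoms are C1–C8a, the bridge is C9, ring A is C1'–C6'. Compounds 1 and 4 are taken to be catalogue chemicals.

## Structural features

The target is a 3‑methylisocoumarin (1H‑isochromen‑1‑one: lactone C1, O2, methyl‑bearing C3, C4–H, fused at C4a/C8a). Its benzo ring carries OH at C6, OMe at C8 and, at C5, a methylene bridge C9 to C1' of ring A. Ring A is a tetrasubstituted benzene with OMe at C2', OH at C4' and a methoxymethyl group at C6', so C1' is flanked on both sides. There is no stereocentre, so nothing stands next to anything stereochemically and no enantiomer has to be selected. The fragile parts are the enol lactone (opened by alkoxide or hydroxide, converted by amines), the two free phenols, and the electron‑rich diarylmethane (acid‑induced debenzylation, oxidation). The real difficulty is regiochemical. The benzo ring is pentasubstituted with C4a, C5 and C6 in a row. Both rings are the same 3‑hydroxy‑5‑methoxybenzyl unit, substituted para to OH in ring A and ortho to OH in the isocoumarin ring, and each keeps one OH and one OMe that must stay differentiated. The key step exploits the C1(=O)–O2–C3(Me)=C4 enol lactone: it is the dehydrated form of a 2‑(2‑oxopropyl)benzoic acid, whose carboxyl carbon C1 and ketone carbon C3 are the two carbons of the C1=C2 enol double bond of a 2‑methylindan‑1‑one.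

## Logic of the disconnections

19 from 18: the two phenolic O–H bonds are traced back to aryl O–acetyl bonds. The acetates lower the electron density of both arenes for the oxidative step. The forward cleavage must spare the enol lactone, which calls for acid methanolysis and not alkoxide.

18 from 16 through 17: the O2–C1 bond is cut, and the two carbonyl‑level carbons C1 and C3 are rejoined as the C1=C2 double bond of 16. This turns the oxygen heterocycle into a carbocycle that an acylation can build, and the ring oxygen is inserted only once the whole carbon skeleton exists. The forward step needs ozone to choose the enol ether over two oxygenated arenes, and needs 17 to close to the six‑membered enol lactone.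

16 from 15: the O–Si bond is cut. Only C2 of 15 carries α‑hydrogen, so enolisation has one direction. The silylation must be non‑nucleophilic toward the aryl acetates.

15 from 13 through 14: the acyl–aryl bond C1–C7a (indanone numbering) is cut. In 13 a single ring carbon ortho to the side chain is still free, so the closure has no regiochemical choice. The bicyclic ketone becomes a monocyclic diarylmethane acid. The Lewis acid must leave the methyl ether next to the new carbonyl, the acetates and the bridge intact.

13 from 12 from 11: first the two acetyl C–O bonds, then the ethyl ester C–O and the aryl O–Si bond are cut. Hydroxide removes ester and silyl group in one operation, and acetylation then installs the groups wanted for the acylation and the ozonolysis. The demand is exclusion of air while the phenoxides are present.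

11 from 10: the C9–H bond is exchanged for C9–OH. This lets the bridge be made by carbonyl addition. The forward reduction must trap the benzhydryl cation with hydride before the neighbouring methoxymethyl oxygen does.

10 from 3 and 7 through 8 and 9: the C9–C1' bond is cut. This is the convergent cut; it joins two halves of similar size that both descend from 1. It demands lithiation of 3 only at the carbon between OMe and CH2OMe, and addition of 8 to the aldehyde of 9 in preference to its ester.

7 from 6: the C5–C9 bond (aryl–formyl) is cut. An ortho‑specific formylation of the phenol places the future bridge carbon and at the same time occupies one of the two positions ortho to the side chain, which makes the later ring closure unambiguous. The demand is a preference for the ortho carbon para to OMe over the one between the two oxygens.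

6 from 5 from 1 and 4: the C=C bond of 5 is cut. It brings in the three carbons that become C4, C3 and the 3‑methyl group, together with the future C1 carboxyl, in one olefination without protecting the phenol.

3 from 2 from 1: the benzylic C–O bond of the methyl ether is traced to the aldehyde and the O–Si bond to the phenol. The bulky silyl group is chosen for what it must do later, which is to block lithiation at both carbons next to its oxygen.

## Other disconnections considered

Alternative 1: The cut removes C5–C9 and C4a–C4 at once. An aryl iodide, methyl 2‑iodo‑6‑methoxy‑4‑(methoxymethoxy)benzoate (A2), would enter a Catellani relay: palladium and a bicyclic olefin mediator move the metal from the C4a iodide to C5–H. The palladacycle would be alkylated by the ring A benzyl chloride (A3), and ipso Sonogashira‑type termination with propyne (A4) would give the alkynyl benzoate A1. A 6‑endo closure of the ester onto the alkyne and acetal removal would then lead to 19.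
- In favour: three components in one step; the site of benzylation is dictated by the iodide and not by arene nucleophilicity; C1 is already at the carboxyl level, so no oxidative cleavage is needed.
- Against: A3 is a doubly ortho‑substituted, easily ionised benzylic chloride that must add oxidatively to a crowded palladacycle. Direct alkynylation of A2 without relay competes. A4 is a gas. The iodide of A2 sits meta to both oxygens, so electrophilic iodination cannot place it. The alkyne closure must go 6‑endo and not 5‑exo.
- Comparison: on step economy and convergence the alternative is the better plan. On structure it is the equal of the chosen route, since both need ring A functionalised at C1'. On mechanism the chosen route rests on individually classical steps, while here one multi‑stage organometallic cascade has to tolerate the least suitable electrophile.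

Alternative 2: The cut removes C6'–CH2OMe and C1'–C9. The fluoroarene A7 would be lithiated between F and OMe and lose LiF to an aryne. (Methoxymethyl)lithium (A8) would add at C6', the position remote from OMe. The resulting C1' aryllithium, the same species as 8, would add to the isocoumarin‑5‑carbaldehyde A6 to give the racemic benzhydrol A5. Deoxygenation and deprotection would follow.
- In favour: ring A with its methoxymethyl group and the bridge are made in one flask; both new bonds are placed by the polarisation of the aryne; the isocoumarin is complete before the union.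
- Against: A8 is a thermally fragile α‑alkoxy organolithium, usually reached through tin chemistry, and it must survive the temperature at which the aryne forms. The lithiated A7 can itself add to the aryne. A6 offers a lactone carbonyl and an enol‑lactone double bond beside the aldehyde. A6 needs a regioselective C5 formylation that meets the same C5/C7 ambiguity the chosen route avoids.
- Comparison: union by aryllithium addition and later removal of the carbinol oxygen are common to both plans, so on mechanism of the coupling and on the redox detour the two are equal. The alternative is better in convergence. The chosen route is better in functional‑group tolerance at the union, where 9 carries only an ester and a phenoxide.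

Alternative 3: The cut removes C8a–C4a of the benzo ring. The C5‑benzylated diketo‑dioxinone A10 would undergo base‑ and then acid‑mediated intramolecular aldol addition of the dioxinone α‑carbon to the C4a ketone and dehydration, giving the acetonide‑masked resorcylate A9.
- In favour: the arene is built from a chain in which every substituent is already in place, so there is no aromatic substitution regiochemistry at all. The oxygens at C6 and C8 emerge differentiated. The C3 carbon is already a masked ketone, so no ozone is needed near electron‑rich arenes.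
- Against: A10 is a sensitive poly‑β‑carbonyl compound. Its central carbon must be mono‑C‑benzylated with a hindered ring A halide, with O‑alkylation and double alkylation as competitors. Other enolate/ketone pairings can cyclise. After A9 come phenol protection, dioxinone opening, O‑methylation at C8 (the chelated, less reactive hydroxyl), ketal removal with lactonisation, and deprotection.
- Comparison: on structure the alternative is the better plan, since regiochemistry is built in and no oxidation is required. On mechanism both rest on known reaction types and are equal. On step economy and robustness of intermediates the chosen route should be shorter and easier to handle.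

Key step: step 12

## Route

Step 1
Reactants: 1 3‑hydroxy‑5‑methoxybenzaldehyde
Product: 2 3‑methoxy‑5‑(triisopropylsilyloxy)benzaldehyde
Conditions: TIPSCl, imidazole, DMF, rt
Reagents that add atoms: triisopropylsilyl chloride, CC(C)[Si](Cl)(C(C)C)C(C)C
Why: Imidazole‑promoted silylation of a phenol; the bulky TIPS ether is chosen because it later shields both ring carbons next to this oxygen from lithiation and survives organolithium, silane and TFA.

Step 2
Reactants: 2 3‑methoxy‑5‑(triisopropylsilyloxy)benzaldehyde
Product: 3 1‑methoxy‑3‑(methoxymethyl)‑5‑(triisopropylsilyloxy)benzene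
Conditions: MeOSiMe3, Et3SiH, TMSOTf (10 mol%), CH2Cl2, −78 → 0 °C
Reagents that add atoms: methoxytrimethylsilane, CO[Si](C)(C)C
Why: Reductive etherification: the silyl triflate turns aldehyde and MeOSiMe3 into the O‑methyl oxocarbenium ion, which Et3SiH reduces; the aprotic, cold conditions leave the aryl silyl ether alone and replace a separate reduction and O‑methylation.

Step 3
Reactants: 1 3‑hydroxy‑5‑methoxybenzaldehyde; 4 ethyl 2‑(triphenyl‑λ5‑phosphanylidene)propanoate
Product: 5 ethyl (2E)‑3‑(3‑hydroxy‑5‑methoxyphenyl)‑2‑methylprop‑2‑enoate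
Conditions: toluene, 90 °C
Reagents that add atoms: none
Why: Wittig olefination with a stabilised ylide tolerates the free phenol; the E isomer should dominate, and the geometry is irrelevant after step 4.

Step 4
Reactants: 5 ethyl (2E)‑3‑(3‑hydroxy‑5‑methoxyphenyl)‑2‑methylprop‑2‑enoate
Product: 6 ethyl 3‑(3‑hydroxy‑5‑methoxyphenyl)‑2‑methylpropanoate (racemic)
Conditions: H2 (1 atm), 10% Pd/C, EtOAc, rt
Reagents that add atoms: none
Why: Heterogeneous catalytic hydrogenation of the cinnamate C=C; the α‑methyl stereocentre forms racemic and is deleted in step 11.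

Step 5
Reactants: 6 ethyl 3‑(3‑hydroxy‑5‑methoxyphenyl)‑2‑methylpropanoate
Product: 7 ethyl 3‑(2‑formyl‑3‑hydroxy‑5‑methoxyphenyl)‑2‑methylpropanoate (racemic)
Conditions: MgCl2, Et3N, (CH2O)n, MeCN, reflux; then aq. HCl
Reagents that add atoms: paraformaldehyde (as formaldehyde), C=O
Why: Magnesium‑phenoxide ortho‑formylation (Casnati–Skattebøl): formaldehyde is delivered inside the Mg phenoxide complex only to a carbon ortho to OH, so the carbon para to OH stays free for step 10; of the two ortho carbons the one para to OMe is the more nucleophilic, and the position between two oxygens is the disfavoured one in orcinol‑type rings; a second formaldehyde oxidises the Mg benzyloxide to the aldehyde.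

Step 6
Reactants: 3 1‑methoxy‑3‑(methoxymethyl)‑5‑(triisopropylsilyloxy)benzene; 7 ethyl 3‑(2‑formyl‑3‑hydroxy‑5‑methoxyphenyl)‑2‑methylpropanoate
Product: 10 ethyl 3‑[3‑hydroxy‑2‑{hydroxy[2‑methoxy‑6‑(methoxymethyl)‑4‑(triisopropylsilyloxy)phenyl]methyl}‑5‑methoxyphenyl]‑2‑methylpropanoate (mixture of racemic diastereomers), via C1' aryllithium of ring A 8 (not isolated), via sodium phenoxide of the salicylaldehyde 9 (not isolated)
Conditions: 3, n‑BuLi, Et2O, 0 °C → rt; 7, NaH, THF, 0 °C; combine at −78 → −40 °C; aq. NH4Cl; used crude
Reagents that add atoms: none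
Why: Directed ortho‑metalation followed by 1,2‑addition: in ether without diamine, n‑BuLi is guided by OMe and CH2OMe together to the carbon between them while the TIPS ether blocks the other two ring positions, and the hindered aryllithium 8 should add to the aldehyde of the pre‑formed phenoxide 9 faster than to the α‑branched ester at −78 °C; the carbinol stereocentre is uncontrolled and is removed in step 7.

Step 7
Reactants: 10 ethyl 3‑[3‑hydroxy‑2‑{hydroxy[2‑methoxy‑6‑(methoxymethyl)‑4‑(triisopropylsilyloxy)phenyl]methyl}‑5‑methoxyphenyl]‑2‑methylpropanoate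
Product: 11 ethyl 3‑[3‑hydroxy‑5‑methoxy‑2‑{[2‑methoxy‑6‑(methoxymethyl)‑4‑(triisopropylsilyloxy)phenyl]methyl}phenyl]‑2‑methylpropanoate (racemic)
Conditions: Et3SiH, TFA, CH2Cl2, −40 → 0 °C
Reagents that add atoms: none
Why: Ionic hydrogenation: TFA ionises the doubly benzylic carbinol, whose cation is stabilised by ortho‑OH/para‑OMe on one ring and ortho‑OMe/para‑OSi on the other, and Et3SiH delivers hydride; the aryl silyl ether, the ester and the methoxymethyl group (meta to both oxygens, not ionisable) should be left alone.

Step 8
Reactants: 11 ethyl 3‑[3‑hydroxy‑5‑methoxy‑2‑{[2‑methoxy‑6‑(methoxymethyl)‑4‑(triisopropylsilyloxy)phenyl]methyl}phenyl]‑2‑methylpropanoate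
Product: 12 3‑[3‑hydroxy‑2‑{[4‑hydroxy‑2‑methoxy‑6‑(methoxymethyl)phenyl]methyl}‑5‑methoxyphenyl]‑2‑methylpropanoic acid (racemic)
Conditions: KOH, MeOH/H2O (degassed), 65 °C; then 1 M HCl
Reagents that add atoms: potassium hydroxide, [K+].[OH-]
Why: Saponification of the ester; hydroxide also cleaves the aryl silyl ether because phenoxide is a good leaving group from silicon, so one operation frees the acid and the ring A phenol, and exclusion of air protects the phenoxides.

Step 9
Reactants: 12 3‑[3‑hydroxy‑2‑{[4‑hydroxy‑2‑methoxy‑6‑(methoxymethyl)phenyl]methyl}‑5‑methoxyphenyl]‑2‑methylpropanoic acid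
Product: 13 3‑[3‑acetoxy‑2‑{[4‑acetoxy‑2‑methoxy‑6‑(methoxymethyl)phenyl]methyl}‑5‑methoxyphenyl]‑2‑methylpropanoic acid (racemic)
Conditions: Ac2O, aq. NaOH, ice, 0 °C; then 1 M HCl to pH 3
Reagents that add atoms: acetic anhydride, CC(=O)OC(C)=O
Why: Acetylation of phenoxides with Ac2O in cold aqueous alkali (Chattaway conditions); a mixed anhydride of the carboxylate cannot persist in water, so only the two aryl acetates form and the acid returns on acidification.

Step 10
Reactants: 13 3‑[3‑acetoxy‑2‑{[4‑acetoxy‑2‑methoxy‑6‑(methoxymethyl)phenyl]methyl}‑5‑methoxyphenyl]‑2‑methylpropanoic acid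
Product: 15 5‑acetoxy‑4‑{[4‑acetoxy‑2‑methoxy‑6‑(methoxymethyl)phenyl]methyl}‑7‑methoxy‑2‑methylindan‑1‑one (racemic), via acid chloride 14 (not isolated)
Conditions: (COCl)2, DMF (cat.), CH2Cl2, 0 °C → rt; then SnCl4, CH2Cl2, −20 → 0 °C
Reagents that add atoms: none
Why: Intramolecular Friedel–Crafts acylation closing the five‑membered ring: the acyl chloride–SnCl4 complex can reach only the single free carbon ortho to the chain, which is activated by the ortho OMe; the acetates prevent O‑acylation and damp ipso attack on the diarylmethane, and SnCl4 at low temperature is chosen to spare the methyl ether next to the new carbonyl.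

Step 11
Reactants: 15 5‑acetoxy‑4‑{[4‑acetoxy‑2‑methoxy‑6‑(methoxymethyl)phenyl]methyl}‑7‑methoxy‑2‑methylindan‑1‑one
Product: 16 6‑acetoxy‑7‑{[4‑acetoxy‑2‑methoxy‑6‑(methoxymethyl)phenyl]methyl}‑4‑methoxy‑2‑methyl‑3‑(trimethylsilyloxy)‑1H‑indene (the C1=C2 silyl enol ether of 15)
Conditions: TMSOTf (1.15 equiv), Et3N, CH2Cl2, −20 → 0 °C; pentane, cold aq. NaHCO3; used crude
Reagents that add atoms: trimethylsilyl trifluoromethanesulfonate, C[Si](C)(C)OS(=O)(=O)C(F)(F)F
Why: Soft enolisation and O‑silylation of a ketone: only C2 carries α‑hydrogen, so a single tetrasubstituted enol ether can form and the racemic centre disappears; the conditions are non‑nucleophilic toward the aryl acetates, and limiting TMSOTf and temperature avoids silylating the acetate methyl groups.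

Step 12
Reactants: 16 6‑acetoxy‑7‑{[4‑acetoxy‑2‑methoxy‑6‑(methoxymethyl)phenyl]methyl}‑4‑methoxy‑2‑methyl‑3‑(trimethylsilyloxy)‑1H‑indene
Product: 18 6‑acetoxy‑5‑{[4‑acetoxy‑2‑methoxy‑6‑(methoxymethyl)phenyl]methyl}‑8‑methoxy‑3‑methyl‑1H‑isochromen‑1‑one, via keto acid 17 (not isolated)
Conditions: O3 (to the Sudan Red 7B end point), CH2Cl2/MeOH 4:1, −78 °C; Me2S, −78 °C → rt; then TFAA, CH2Cl2, 0 °C → rt
Reagents that add atoms: ozone, [O-][O+]=O
Why: Ozone adds as a 1,3‑dipole across the electron‑rich C1=C2 bond of 16, and the primary ozonide fragments so that the silyloxy carbon leaves as the silyl ester and the methyl‑bearing carbon as a carbonyl oxide, which methanol traps and Me2S reduces to the methyl ketone; methanolysis of the silyl ester gives keto acid 17. The closest known reaction types are the ozonolysis of cyclic silyl enol ethers to keto acids and the anhydride‑mediated enol lactonisation of 2‑(2‑oxopropyl)benzoic acids to 3‑methylisocoumarins. TFAA converts the carboxyl into a mixed anhydride, and the enol oxygen of the C3 ketone attacks C1 in a 6‑exo‑trig closure that forms O2–C1, the one new skeletal bond and the one new ring. No stereocentre is formed. The selectivity needed is that of ozone for the enol ether over two oxygenated arenes and the benzylic bridge: the silyl enol ether reacts orders of magnitude faster, both phenols are masked as electron‑poor acetates, and ozone is dosed to an indicator end point at −78 °C. The orientation of the lactone is fixed by the skeleton, because the enol carbon C1 already sits next to the methoxy‑bearing carbon in 15.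

Step 13
Reactants: 18 6‑acetoxy‑5‑{[4‑acetoxy‑2‑methoxy‑6‑(methoxymethyl)phenyl]methyl}‑8‑methoxy‑3‑methyl‑1H‑isochromen‑1‑one
Product: 19 6‑hydroxy‑5‑{[4‑hydroxy‑2‑methoxy‑6‑(methoxymethyl)phenyl]methyl}‑8‑methoxy‑3‑methyl‑1H‑isochromen‑1‑one (target)
Conditions: HCl (ca. 1 M in MeOH), 40 °C
Reagents that add atoms: none
Why: Acid‑catalysed transesterification of the two aryl acetates with methanol; the isocoumarin lactone, which alkoxide could open, is stable to dilute HCl in methanol, and the benzylic methyl ether can only exchange degenerately.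

## Compound list

1 | 3‑hydroxy‑5‑methoxybenzaldehyde | O=Cc1cc(O)cc(OC)c1 | starting material
2 | 3‑methoxy‑5‑(triisopropylsilyloxy)benzaldehyde | O=Cc1cc(OC)cc(O[Si](C(C)C)(C(C)C)C(C)C)c1 | intermediate
3 | 1‑methoxy‑3‑(methoxymethyl)‑5‑(triisopropylsilyloxy)benzene | COCc1cc(OC)cc(O[Si](C(C)C)(C(C)C)C(C)C)c1 | intermediate
4 | ethyl 2‑(triphenyl‑λ5‑phosphanylidene)propanoate | CCOC(=O)C(C)=P(c1ccccc1)(c1ccccc1)c1ccccc1 | starting material
5 | ethyl (2E)‑3‑(3‑hydroxy‑5‑methoxyphenyl)‑2‑methylprop‑2‑enoate | CCOC(=O)/C(C)=C/c1cc(O)cc(OC)c1 | intermediate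
6 | ethyl 3‑(3‑hydroxy‑5‑methoxyphenyl)‑2‑methylpropanoate (racemic) | CCOC(=O)C(C)Cc1cc(O)cc(OC)c1 | intermediate
7 | ethyl 3‑(2‑formyl‑3‑hydroxy‑5‑methoxyphenyl)‑2‑methylpropanoate (racemic) | CCOC(=O)C(C)Cc1cc(OC)cc(O)c1C=O | intermediate
8 | [2‑methoxy‑6‑(methoxymethyl)‑4‑(triisopropylsilyloxy)phenyl]lithium | COCc1cc(O[Si](C(C)C)(C(C)C)C(C)C)cc(OC)c1[Li] | intermediate (not isolated)
9 | sodium 3‑(3‑ethoxy‑2‑methyl‑3‑oxopropyl)‑2‑formyl‑5‑methoxyphenolate | CCOC(=O)C(C)Cc1cc(OC)cc([O-])c1C=O.[Na+] | intermediate (not isolated)
10 | ethyl 3‑[3‑hydroxy‑2‑{hydroxy[2‑methoxy‑6‑(methoxymethyl)‑4‑(triisopropylsilyloxy)phenyl]methyl}‑5‑methoxyphenyl]‑2‑methylpropanoate (diastereomer mixture, racemic) | CCOC(=O)C(C)Cc1cc(OC)cc(O)c1C(O)c1c(OC)cc(O[Si](C(C)C)(C(C)C)C(C)C)cc1COC | intermediate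
11 | ethyl 3‑[3‑hydroxy‑5‑methoxy‑2‑{[2‑methoxy‑6‑(methoxymethyl)‑4‑(triisopropylsilyloxy)phenyl]methyl}phenyl]‑2‑methylpropanoate (racemic) | CCOC(=O)C(C)Cc1cc(OC)cc(O)c1Cc1c(OC)cc(O[Si](C(C)C)(C(C)C)C(C)C)cc1COC | intermediate
12 | 3‑[3‑hydroxy‑2‑{[4‑hydroxy‑2‑methoxy‑6‑(methoxymethyl)phenyl]methyl}‑5‑methoxyphenyl]‑2‑methylpropanoic acid (racemic) | OC(=O)C(C)Cc1cc(OC)cc(O)c1Cc1c(OC)cc(O)cc1COC | intermediate
13 | 3‑[3‑acetoxy‑2‑{[4‑acetoxy‑2‑methoxy‑6‑(methoxymethyl)phenyl]methyl}‑5‑methoxyphenyl]‑2‑methylpropanoic acid (racemic) | OC(=O)C(C)Cc1cc(OC)cc(OC(C)=O)c1Cc1c(OC)cc(OC(C)=O)cc1COC | intermediate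
14 | 3‑[3‑acetoxy‑2‑{[4‑acetoxy‑2‑methoxy‑6‑(methoxymethyl)phenyl]methyl}‑5‑methoxyphenyl]‑2‑methylpropanoyl chloride (racemic) | ClC(=O)C(C)Cc1cc(OC)cc(OC(C)=O)c1Cc1c(OC)cc(OC(C)=O)cc1COC | intermediate (not isolated)
15 | 5‑acetoxy‑4‑{[4‑acetoxy‑2‑methoxy‑6‑(methoxymethyl)phenyl]methyl}‑7‑methoxy‑2‑methylindan‑1‑one (racemic) | COCc1cc(OC(C)=O)cc(OC)c1Cc1c(OC(C)=O)cc(OC)c2c1CC(C)C2=O | intermediate
16 | 6‑acetoxy‑7‑{[4‑acetoxy‑2‑methoxy‑6‑(methoxymethyl)phenyl]methyl}‑4‑methoxy‑2‑methyl‑3‑(trimethylsilyloxy)‑1H‑indene | COCc1cc(OC(C)=O)cc(OC)c1Cc1c(OC(C)=O)cc(OC)c2c1CC(C)=C2O[Si](C)(C)C | intermediate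
17 | 4‑acetoxy‑3‑{[4‑acetoxy‑2‑methoxy‑6‑(methoxymethyl)phenyl]methyl}‑6‑methoxy‑2‑(2‑oxopropyl)benzoic acid | COCc1cc(OC(C)=O)cc(OC)c1Cc1c(OC(C)=O)cc(OC)c(C(=O)O)c1CC(C)=O | intermediate (not isolated)
18 | 6‑acetoxy‑5‑{[4‑acetoxy‑2‑methoxy‑6‑(methoxymethyl)phenyl]methyl}‑8‑methoxy‑3‑methyl‑1H‑isochromen‑1‑one | COCc1cc(OC(C)=O)cc(OC)c1Cc1c(OC(C)=O)cc(OC)c2c(=O)oc(C)cc12 | intermediate
19 | 6‑hydroxy‑5‑{[4‑hydroxy‑2‑methoxy‑6‑(methoxymethyl)phenyl]methyl}‑8‑methoxy‑3‑methyl‑1H‑isochromen‑1‑one | COCc1cc(O)cc(OC)c1Cc1c(O)cc(OC)c2c(=O)oc(C)cc12 | target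

## Step count and least certain steps

Total step count: 13. Longest linear sequence: 11 steps (steps 3–13, from 1 and 4). The two‑step branch 1 → 2 → 3 enters at step 6.

Step 12 (key step). What may go wrong: over‑oxidation of the oxygenated arenes or the benzylic bridge once the enol ether is consumed, or hydrolysis of the silyl enol ether back to the ketone before cleavage, which leaves uncleaved indanone. Fallback: set out from 16 and separate oxygenation from cleavage. Rubottom oxidation (mCPBA, NaHCO3, CH2Cl2, 0 °C; dilute citric acid work‑up) should give the α‑ketol 5‑acetoxy‑4‑{[4‑acetoxy‑2‑methoxy‑6‑(methoxymethyl)phenyl]methyl}‑2‑hydroxy‑7‑methoxy‑2‑methylindan‑1‑one F1. Cleavage of this tertiary α‑ketol with periodic acid in aqueous THF should give keto acid 17, which TFAA closes as before. The fallback returns to the route at 18.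

Step 6. What may go wrong: deprotonation at the benzylic methoxymethyl carbon followed by Wittig rearrangement, or lithiation at a ring carbon next to the silyl ether, either of which gives the wrong connectivity; proton transfer from the ester α‑position may also quench the aryllithium. Fallback: set out from 2 and make the same aryllithium by hydroxyl‑directed lithiation and halogen–metal exchange.
- NaBH4 should give [3‑methoxy‑5‑(triisopropylsilyloxy)phenyl]methanol F2.
- Alkoxide‑directed lithiation with n‑BuLi (2.2 equiv) between CH2OLi and OMe, where no benzylic deprotonation is possible, and an iodine quench should give [2‑iodo‑3‑methoxy‑5‑(triisopropylsilyloxy)phenyl]methanol F3.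
- O‑Methylation (MeI, Ag2O) should give 2‑iodo‑1‑methoxy‑3‑(methoxymethyl)‑5‑(triisopropylsilyloxy)benzene F4.
- Iodine–lithium exchange (n‑BuLi, −78 °C) should deliver 8, from which the route continues to 10.

Step 5. What may go wrong: formylation at the ortho carbon between the two oxygen substituents, or condensation of the phenol with formaldehyde to methylene‑bridged dimers. Fallback: set out from 4 and the symmetric catalogue aldehyde 3,5‑dihydroxybenzaldehyde F5, so that symmetry removes the ortho/ortho choice.
- Wittig olefination should give ethyl (2E)‑3‑(3,5‑dihydroxyphenyl)‑2‑methylprop‑2‑enoate F6.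
- Hydrogenation should give ethyl 3‑(3,5‑dihydroxyphenyl)‑2‑methylpropanoate F7.
- Vilsmeier–Haack formylation (POCl3, DMF), which in 5‑alkylresorcinols goes next to the alkyl group, should give ethyl 3‑(2‑formyl‑3,5‑dihydroxyphenyl)‑2‑methylpropanoate F8.
- Selective methylation of the non‑chelated hydroxyl para to the formyl group (MeI 1.05 equiv, K2CO3, acetone) should give 7, where the route is rejoined.

Step 10. What may go wrong: slow acylation at a carbon para to an acetoxy group, so that Lewis‑acid side processes take over (chelation‑assisted loss of the methyl ether next to the new carbonyl, acetate migration). Fallback: set out from 12 and cyclise before acetylation. Eaton's reagent (P2O5/MsOH, rt) acts on the free acid, and the free hydroxyl para to the closing carbon accelerates ring closure. This should give 5‑hydroxy‑4‑{[4‑hydroxy‑2‑methoxy‑6‑(methoxymethyl)phenyl]methyl}‑7‑methoxy‑2‑methylindan‑1‑one F9. Acetylation (Ac2O, pyridine) then gives 15, where the route is rejoined.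

Step 7. What may go wrong: capture of the benzhydryl cation by the oxygen of the neighbouring methoxymethyl group (cyclic oxonium ion, then loss of methyl to a dihydroisobenzofuran), or oligomerisation of the ortho‑quinone methide before hydride transfer. Fallback: set out from 10 and cleave the doubly benzylic C–O bond by heterogeneous hydrogenolysis (H2, Pd/C, EtOAc, trace AcOH), which involves no free cation in solution. It returns directly at 11 and makes no compound outside the list (F0).

## Further compounds

F1 | step 12 | 5‑acetoxy‑4‑{[4‑acetoxy‑2‑methoxy‑6‑(methoxymethyl)phenyl]methyl}‑2‑hydroxy‑7‑methoxy‑2‑methylindan‑1‑one (racemic) | COCc1cc(OC(C)=O)cc(OC)c1Cc1c(OC(C)=O)cc(OC)c2c1CC(C)(O)C2=O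
F2 | step 6 | [3‑methoxy‑5‑(triisopropylsilyloxy)phenyl]methanol | OCc1cc(OC)cc(O[Si](C(C)C)(C(C)C)C(C)C)c1
F3 | step 6 | [2‑iodo‑3‑methoxy‑5‑(triisopropylsilyloxy)phenyl]methanol | OCc1cc(O[Si](C(C)C)(C(C)C)C(C)C)cc(OC)c1I
F4 | step 6 | 2‑iodo‑1‑methoxy‑3‑(methoxymethyl)‑5‑(triisopropylsilyloxy)benzene | COCc1cc(O[Si](C(C)C)(C(C)C)C(C)C)cc(OC)c1I
F5 | step 5 | 3,5‑dihydroxybenzaldehyde | O=Cc1cc(O)cc(O)c1
F6 | step 5 | ethyl (2E)‑3‑(3,5‑dihydroxyphenyl)‑2‑methylprop‑2‑enoate | CCOC(=O)/C(C)=C/c1cc(O)cc(O)c1
F7 | step 5 | ethyl 3‑(3,5‑dihydroxyphenyl)‑2‑methylpropanoate (racemic) | CCOC(=O)C(C)Cc1cc(O)cc(O)c1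
F8 | step 5 | ethyl 3‑(2‑formyl‑3,5‑dihydroxyphenyl)‑2‑methylpropanoate (racemic) | CCOC(=O)C(C)Cc1cc(O)cc(O)c1C=O
F9 | step 10 | 5‑hydroxy‑4‑{[4‑hydroxy‑2‑methoxy‑6‑(methoxymethyl)phenyl]methyl}‑7‑methoxy‑2‑methylindan‑1‑one (racemic) | COCc1cc(O)cc(OC)c1Cc1c(O)cc(OC)c2c1CC(C)C2=O
F0 | step 7 | none | none
A1 | alternative 1 | methyl 6‑methoxy‑3‑{[2‑methoxy‑6‑(methoxymethyl)‑4‑(methoxymethoxy)phenyl]methyl}‑4‑(methoxymethoxy)‑2‑(prop‑1‑yn‑1‑yl)benzoate | COCc1cc(OCOC)cc(OC)c1Cc1c(OCOC)cc(OC)c(C(=O)OC)c1C#CC
A2 | alternative 1 | methyl 2‑iodo‑6‑methoxy‑4‑(methoxymethoxy)benzoate | COC(=O)c1c(I)cc(OCOC)cc1OC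
A3 | alternative 1 | 2‑(chloromethyl)‑1‑methoxy‑3‑(methoxymethyl)‑5‑(methoxymethoxy)benzene | COCc1cc(OCOC)cc(OC)c1CCl
A4 | alternative 1 | propyne | CC#C
A5 | alternative 2 | 5‑{hydroxy[2‑methoxy‑6‑(methoxymethyl)‑4‑(triisopropylsilyloxy)phenyl]methyl}‑8‑methoxy‑6‑(methoxymethoxy)‑3‑methyl‑1H‑isochromen‑1‑one (racemic) | COCc1cc(O[Si](C(C)C)(C(C)C)C(C)C)cc(OC)c1C(O)c1c(OCOC)cc(OC)c2c(=O)oc(C)cc12
A6 | alternative 2 | 8‑methoxy‑6‑(methoxymethoxy)‑3‑methyl‑1‑oxo‑1H‑isochromene‑5‑carbaldehyde | O=Cc1c(OCOC)cc(OC)c2c(=O)oc(C)cc12
A7 | alternative 2 | 1‑fluoro‑3‑methoxy‑5‑(triisopropylsilyloxy)benzene | COc1cc(F)cc(O[Si](C(C)C)(C(C)C)C(C)C)c1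
A8 | alternative 2 | (methoxymethyl)lithium | [Li]COC
A9 | alternative 3 | 7‑hydroxy‑6‑{[2‑methoxy‑6‑(methoxymethyl)‑4‑(methoxymethoxy)phenyl]methyl}‑2,2‑dimethyl‑5‑[(2‑methyl‑1,3‑dioxolan‑2‑yl)methyl]‑4H‑1,3‑benzodioxin‑4‑one | COCc1cc(OCOC)cc(OC)c1Cc1c(O)cc2OC(C)(C)OC(=O)c2c1CC1(C)OCCO1
A10 | alternative 3 | 6‑[3‑{[2‑methoxy‑6‑(methoxymethyl)‑4‑(methoxymethoxy)phenyl]methyl}‑5‑(2‑methyl‑1,3‑dioxolan‑2‑yl)‑2,4‑dioxopentyl]‑2,2‑dimethyl‑4H‑1,3‑dioxin‑4‑one | CC1(C)OC(=O)C=C(CC(=O)C(Cc2c(OC)cc(OCOC)cc2COC)C(=O)CC2(C)OCCO2)O1
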